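**Assumption:** the SMILES is read as the (3R,4S,5R)-oxolane (the olivil skeleton), which maps onto the D-malate series; diethyl (R)-malate is taken as the purchasable chiral-pool source.

## Retrosynthetic overview

1. Target 11 ⇒ mono-benzyl ether 10 (final O-debenzylation).
2. 10 ⇒ acyclic triol 9 by opening the benzylic C7–O bond. The oxolane is the only ring in the target and is formed last, by a photochemical dehydrogenative quinone-methide cyclisation that also sets C7.
3. 9 ⇒ dioxolanone acid 8 (LiAlH4), i.e. a 2,3-dibenzyl-2-hydroxysuccinate.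
4. 8 ⇒ diethyl (R)-malate 3 by two benzylations with the same bromide 2: at C3 through the alkoxide–enolate (sets C8), then at C2 through a temporary cis-pivalaldehyde dioxolanone (sets the quaternary C8' with retention).
5. The phenol of the first-installed ring is freed before the second benzylation, so only that ring can form the quinone methide.

## Route

**Step 1**
Reactants: 1, 4-(benzyloxy)-3-methoxybenzyl alcohol
Product: 2, 4-(benzyloxy)-3-methoxybenzyl bromide
Conditions: PBr3 (0.4 equiv), Et2O, 0 °C
Reagents that add atoms: phosphorus tribromide, BrP(Br)Br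
Why: Standard SN2 bromination of a primary benzylic alcohol; the electron-rich bromide is used fresh.

**Step 2**
Reactants: 3, diethyl (R)-malate; 2, 4-(benzyloxy)-3-methoxybenzyl bromide
Product: 4, diethyl (2R,3S)-3-[4-(benzyloxy)-3-methoxybenzyl]-2-hydroxybutanedioate
Conditions: LiHMDS (2.2 equiv), THF, −78 → −20 °C; then 2, −78 → 0 °C
Reagents that add atoms: none
Why: Fráter–Seebach alkylation of the chelated lithium alkoxide–enolate dianion, in which the bromide enters anti to the C2 substituent (about 10:1) and the purchased C2 centre sets C3 (future C8) as S.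

**Step 3**
Reactants: 4
Product: 5, (2R,3S)-3-[4-(benzyloxy)-3-methoxybenzyl]-2-hydroxybutanedioic acid
Conditions: KOH, EtOH–H2O, rt; then aq. HCl
Reagents that add atoms: hydroxide/water, [OH-]
Why: Plain ester saponification; the carboxylate α-CH does not epimerise at room temperature.

**Step 4**
Reactants: 5
Product: 6, (2S)-3-[4-(benzyloxy)-3-methoxyphenyl]-2-[(2R,4R)-2-tert-butyl-5-oxo-1,3-dioxolan-4-yl]propanoic acid (cis-dioxolanone)
Conditions: t-BuCHO (3 equiv), TsOH·H2O (cat.), H2SO4 (cat.), pentane–CH2Cl2, reflux, Dean–Stark; cis isomer purified by recrystallisation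
Reagents that add atoms: pivalaldehyde, CC(C)(C)C=O
Why: Seebach acetalisation of the α-hydroxy acid unit gives the five-membered dioxolanone, and the thermodynamically preferred cis isomer places the new acetal centre (R) under control of the purchased C2 centre (self-regeneration of stereocentres).

**Step 5**
Reactants: 6
Product: 7, (2S)-2-[(2R,4R)-2-tert-butyl-5-oxo-1,3-dioxolan-4-yl]-3-(4-hydroxy-3-methoxyphenyl)propanoic acid
Conditions: H2 (1 atm), 10% Pd/C, EtOAc, rt
Reagents that add atoms: none
Why: Neutral hydrogenolysis of the aryl benzyl ether leaves the acylal and both stereocentres untouched and frees the phenol of the ring that must later become the quinone methide.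

**Step 6**
Reactants: 7; 2, 4-(benzyloxy)-3-methoxybenzyl bromide
Product: 8, (2S)-2-[(2R,4R)-4-[4-(benzyloxy)-3-methoxybenzyl]-2-tert-butyl-5-oxo-1,3-dioxolan-4-yl]-3-(4-hydroxy-3-methoxyphenyl)propanoic acid
Conditions: LiHMDS (3.3 equiv), THF, −78 °C; then 2 (1.1 equiv), −78 → −30 °C
Reagents that add atoms: none
Why: Seebach dioxolanone enolate alkylation in which the bromide attacks anti to the tert-butyl group, so the quaternary carbinol carbon (future C8', R) is rebuilt with retention; the lithium phenoxide and carboxylate are far less nucleophilic than the enolate at this temperature.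

**Step 7**
Reactants: 8
Product: 9, (2R,3R)-2-[4-(benzyloxy)-3-methoxybenzyl]-3-(4-hydroxy-3-methoxybenzyl)butane-1,2,4-triol
Conditions: LiAlH4 (6 equiv), THF, 0 °C → reflux; Rochelle-salt work-up
Reagents that add atoms: none
Why: Hydride reduction of the acid and the dioxolanone carbonyl gives both CH2OH groups and collapses the acetal (to neopentyl alcohol) to release the tertiary OH, with no bond to either stereocentre broken.

**Step 8**
Reactants: 9
Product: 10, (3R,4S,5R)-3-[4-(benzyloxy)-3-methoxybenzyl]-5-(4-hydroxy-3-methoxyphenyl)-4-(hydroxymethyl)oxolan-3-ol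
Conditions: 4CzIPN (2 mol%), Co(dmgH)2(py)Cl (5 mol%), 2,4,6-collidine (0.5 equiv), degassed MeCN (0.01 M), 456 nm LEDs, Ar, rt (H2 evolved); stop at about 90% conversion
Reagents that add atoms: none
Why: Proposed new method: photocatalytic acceptorless dehydrogenation of a free 4-alkylguaiacol to its p-quinone methide with in situ 5-exo-trig oxa-1,6-addition. Excited 4CzIPN oxidises the collidine-bound phenol by PCET, while the O-benzylated ring is harder to oxidise and cannot form a quinone methide. The cobaloxime then removes the weak benzylic C7–H of the phenoxyl radical (radical desaturation, H2 released). The quinone methide is trapped by the C9' primary OH, the only hydroxyl that gives a five-membered ring, with the aryl group settling trans to the C8 CH2OH and anti to the C8' benzyl, which sets C7 as R. The closest known chemistry is DDQ, Ag2O or flavoenzyme quinone-methide formation from 4-alkylphenols, and photoredox/cobaloxime dehydrogenative desaturation and C–H/O–H coupling.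

**Step 9**
Reactants: 10
Product: 11, (3R,4S,5R)-5-(4-hydroxy-3-methoxyphenyl)-3-(4-hydroxy-3-methoxybenzyl)-4-(hydroxymethyl)oxolan-3-ol (target)
Conditions: H2 (1 atm), 10% Pd/C, EtOAc–EtOH, rt, stopped as soon as 10 is consumed
Reagents that add atoms: none
Why: Neutral hydrogenolysis of the aryl benzyl ether is faster than cleavage of the cyclic benzylic C7–O bond, and the acid-free conditions avoid rearrangement to the cyclo-lignan.

## Compound list

1 | 4-(benzyloxy)-3-methoxybenzyl alcohol | COc1cc(CO)ccc1OCc1ccccc1 | starting material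
2 | 4-(benzyloxy)-3-methoxybenzyl bromide | COc1cc(CBr)ccc1OCc1ccccc1 | intermediate
3 | diethyl (R)-malate | CCOC(=O)[C@H](O)CC(=O)OCC | starting material
4 | diethyl (2R,3S)-3-[4-(benzyloxy)-3-methoxybenzyl]-2-hydroxybutanedioate | CCOC(=O)[C@H](O)[C@H](Cc1ccc(OCc2ccccc2)c(OC)c1)C(=O)OCC | intermediate
5 | (2R,3S)-3-[4-(benzyloxy)-3-methoxybenzyl]-2-hydroxybutanedioic acid | OC(=O)[C@H](O)[C@H](Cc1ccc(OCc2ccccc2)c(OC)c1)C(=O)O | intermediate
6 | (2S)-3-[4-(benzyloxy)-3-methoxyphenyl]-2-[(2R,4R)-2-tert-butyl-5-oxo-1,3-dioxolan-4-yl]propanoic acid | CC(C)(C)[C@@H]1O[C@@H](C(=O)O1)[C@H](Cc2ccc(OCc3ccccc3)c(OC)c2)C(=O)O | intermediate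
7 | (2S)-2-[(2R,4R)-2-tert-butyl-5-oxo-1,3-dioxolan-4-yl]-3-(4-hydroxy-3-methoxyphenyl)propanoic acid | CC(C)(C)[C@@H]1O[C@@H](C(=O)O1)[C@H](Cc2ccc(O)c(OC)c2)C(=O)O | intermediate
8 | (2S)-2-[(2R,4R)-4-[4-(benzyloxy)-3-methoxybenzyl]-2-tert-butyl-5-oxo-1,3-dioxolan-4-yl]-3-(4-hydroxy-3-methoxyphenyl)propanoic acid | CC(C)(C)[C@@H]1O[C@@](Cc2ccc(OCc3ccccc3)c(OC)c2)(C(=O)O1)[C@H](Cc4ccc(O)c(OC)c4)C(=O)O | intermediate
9 | (2R,3R)-2-[4-(benzyloxy)-3-methoxybenzyl]-3-(4-hydroxy-3-methoxybenzyl)butane-1,2,4-triol | COc1cc(C[C@](O)(CO)[C@H](Cc2ccc(O)c(OC)c2)CO)ccc1OCc3ccccc3 | intermediate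
10 | (3R,4S,5R)-3-[4-(benzyloxy)-3-methoxybenzyl]-5-(4-hydroxy-3-methoxyphenyl)-4-(hydroxymethyl)oxolan-3-ol | COc1cc(C[C@]2(O)CO[C@@H](c3ccc(O)c(OC)c3)[C@@H]2CO)ccc1OCc4ccccc4 | intermediate
11 | (3R,4S,5R)-5-(4-hydroxy-3-methoxyphenyl)-3-(4-hydroxy-3-methoxybenzyl)-4-(hydroxymethyl)oxolan-3-ol | COc1cc(C[C@]2(O)CO[C@@H](c3ccc(O)c(OC)c3)[C@@H]2CO)ccc1O | target

## Summary

Total steps: 9. Longest linear sequence: 9 (1 → 2 → 4 → … → 11; 8 from the malate 3).

Steps most likely to fail:

1. **Step 8 (proposed new photocyclisation).** Risks are phenoxyl dimerisation and over-oxidation of the product phenol. Fallback: drop the photocatalytic dehydrogenation and close the ring with stoichiometric ground-state DDQ (1.1 equiv, CH2Cl2–pH 7 buffer, 0 °C). This is the established hydride-abstraction route from dibenzylbutane-diol lignans to 7,9'-epoxylignans through the same quinone methide.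
2. **Step 6 (quaternary centre on a trianion with a free phenoxide).** Risks are poor solubility and O-benzylation. Fallback: change the protecting-group plan so the first aryl ring is installed as its N,N-diethylcarbamate (bromide from 2-methoxy-4-methylphenol: ClCONEt2, then NBS). The carbamate survives saponification, acetalisation and the now fully protected dianion alkylation, and is cleaved to the phenol by LiAlH4 in step 7. This deletes step 5 and adds one step for the second bromide.
3. **Step 9 (hydrogenolysis).** The risk is competing cleavage of the benzylic C7–O bond. Fallback: carry the second aryl ring as a TIPS ether (bromide from O-TIPS vanillin: NaBH4, then PBr3) and finish with TBAF, so no hydrogenation follows ring closure.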